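**Retrosynthetic overview**
1. The target (a coumaronochromone) is opened last at C3–C1' and at the furan C2–O bond: 2-(dimethylamino)chromone 13 (rings A and C, chroman and prenyl in place) plus chromene-5,8-quinone 17 (ring B in its oxidised form).
2. C3 of 13 (enaminone carbon) and C1' (ortho to a phenol) are both natural donors. The quinone is the polarity-reversed, acceptor equivalent of the ring B hydroquinone, and loss of Me2NH then closes the furan without any change of oxidation level.
3. 13 comes from acetophenone 8 (C2 and NMe2 from dimethylthiocarbamoyl chloride). 8 comes from 2',4',6'-trihydroxyacetophenone by chroman annulation with isoprene (para-OH masked as pivalate to fix the regiochemistry), then C-prenylation.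
4. 17 comes from 2,5-dimethoxyphenol and prenal (chromenylation), then oxidative demethylation.
5. Ring order: dihydropyran on ring A, then pyranone ring C; separately the chromene on ring B; the furan ring last.

Assumption: the target has no stereocentre and no stereogenic double bond, so it is achiral; "single enantiomer" needs no stereocontrol and the SMILES carry no stereodescriptors (the alkene geometry of transient intermediate 12 is left undefined). Rings A/C are numbered as a chromone (O1, C2, C3, C4=O, C5–C8), ring B with primes. The route is designed from first principles and has not been run; steps 4 and 7 are proposals.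

**Step 1**
Reactants: 1 2',4',6'-trihydroxyacetophenone (dried); 2 pivaloyl chloride
Product: 3 4-acetyl-3,5-dihydroxyphenyl pivalate
Conditions: PivCl (1.05 equiv), iPr2NEt (1.1 equiv), THF, −20 → 0 °C
Reagents that add atoms: pivaloyl chloride (2), CC(C)(C)C(Cl)=O
Why: Selective O-acylation of the most acidic, non-chelated phenol (para to the acetyl group), while the two ortho hydroxyls are hydrogen-bonded and hindered; the ester later forces the pyran ring to close on an ortho oxygen.

**Step 2**
Reactants: 3 4-acetyl-3,5-dihydroxyphenyl pivalate; 4 isoprene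
Product: 5 8-acetyl-7-hydroxy-2,2-dimethylchroman-5-yl pivalate
Conditions: isoprene (1.5 equiv), 85% H3PO4, xylene, 30–35 °C, 24 h (stop near 80% conversion)
Reagents that add atoms: isoprene (4), C=CC(C)=C
Why: Acid-catalysed Friedel–Crafts prenylation at the ring carbon between OH and OPiv, then Markovnikov hydroalkoxylation (chroman annulation of a phenol with isoprene); the only free hydroxyl next to the new side chain is the one ortho to the acetyl group, so only one chroman regioisomer can form.

**Step 3**
Reactants: 5 8-acetyl-7-hydroxy-2,2-dimethylchroman-5-yl pivalate; 6 prenyl bromide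
Product: 8 1-[5,7-dihydroxy-2,2-dimethyl-6-(3-methylbut-2-enyl)chroman-8-yl]ethanone, via deacylated chromandiol 7 (not isolated)
Conditions: 10% aq KOH (6 equiv), 25 °C, 2 h; then prenyl bromide (1.3 equiv), 0 → 25 °C; 1 M HCl work-up
Reagents that add atoms: prenyl bromide (6), CC(C)=CCBr
Why: Saponification of the aryl pivalate, then C-alkylation of the phloroglucinol-type dianion at the only free ring carbon (between the two phenoxides), the classical aqueous-base C-prenylation of acylphloroglucinols.

**Step 4**
Reactants: 8 1-[5,7-dihydroxy-2,2-dimethyl-6-(3-methylbut-2-enyl)chroman-8-yl]ethanone; 9 dimethylthiocarbamoyl chloride; 10 iodomethane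
Product: 13 2-(dimethylamino)-7-hydroxy-8-(3-methylbut-2-enyl)chromen-4-one carrying a 2,2-dimethyl-3,4-dihydro-2H-pyran ring fused at C5–C6 (ring oxygen on C5, CH2 on C6), via oxothioamide 11 (not isolated), via S-methyl ketene acetal 12 (not isolated)
Conditions: LiN(SiMe3)2 (4.2 equiv), THF, −78 → −20 °C; Me2NC(S)Cl (1.05 equiv), −78 → 0 °C; MeI (1.05 equiv), 0 → 25 °C, then 60 °C, 3 h; aq NH4Cl
Reagents that add atoms: dimethylthiocarbamoyl chloride (9), CN(C)C(Cl)=S
Why: Proposed new method: the polylithiated o-hydroxyacetophenone is acylated at carbon (as in the one-step β-diketone synthesis from polylithiated hydroxyacetophenones and acyl chlorides), the thioenolate is S-methylated to an α-oxo ketene N,S-acetal, and the ortho phenoxide closes the pyranone by addition–elimination with loss of methanethiolate (the known ketene dithioacetal/N,S-acetal route to 2-substituted chromones), all under base so the prenyl group and the free phenol are untouched.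

**Step 5**
Reactants: 14 2,5-dimethoxyphenol; 15 3-methylbut-2-enal
Product: 16 5,8-dimethoxy-2,2-dimethyl-2H-chromene
Conditions: PhB(OH)2 (1.0 equiv), EtCO2H (0.3 equiv), toluene, reflux, Dean–Stark, 24 h
Reagents that add atoms: 3-methylbut-2-enal (15), CC(C)=CC=O
Why: Phenylboronic acid-templated ortho-condensation of the phenol with the enal gives an o-quinone methide that closes by oxa-6π electrocyclisation (chromenylation); the single free ortho position fixes the regiochemistry.

**Step 6**
Reactants: 16 5,8-dimethoxy-2,2-dimethyl-2H-chromene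
Product: 17 2,2-dimethyl-2H-chromene-5,8-dione
Conditions: (NH4)2Ce(NO3)6 (2.5 equiv), MeCN/H2O 2:1, 0 °C, 15 min; use at once
Reagents that add atoms: water, O
Why: Oxidative demethylation of a para-dimethoxyarene by tetravalent cerium gives the para-quinone (carbonyl oxygens from water) and leaves the chromene double bond intact, as for pyrano-fused quinones of the dehydro-α-lapachone type.

**Step 7**
Reactants: 13 the 2-(dimethylamino)chromone of step 4; 17 2,2-dimethyl-2H-chromene-5,8-dione
Product: 19 target coumaronochromone (7-hydroxy-8-prenyl, dimethyldihydropyran fused at C5–C6 with O on C5; furan oxygen joining C2 and C2'; ring B with 5'-OH and a 2,2-dimethyl-2H-pyran fused at C3'–C4' with O on C4'), via aryl hydroquinone adduct 18 (not isolated)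
Conditions: 13 (1.0 equiv), 17 (1.1 equiv, added over 1 h), AcOH/MeCN 1:3, Ar, 25 °C, then 60 °C, 4 h
Reagents that add atoms: 2,2-dimethyl-2H-chromene-5,8-dione (17), CC1(C)C=CC2=C(O1)C(=O)C=CC2=O
Why: Proposed new method: a Nenitzescu-type benzofuran annulation in which the quinone serves as the polarity-reversed (acceptor) equivalent of electron-rich ring B, so that enaminone carbon C3 of 13 adds at C6 of the quinone (beta to the carbonyl that is not deactivated by the ring oxygen), the adduct aromatises to hydroquinone 18, and its ortho hydroxyl displaces dimethylamine at C2 by acid-promoted addition–elimination (the reactivity by which 2-aminochromones hydrolyse to 4-hydroxycoumarins), giving the furan ring and the free 5'-OH in one redox-neutral step; the closest known reaction is the Nenitzescu synthesis of 5-hydroxybenzofurans from tertiary enaminones and quinones.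

**Compound list**
1 | 2',4',6'-trihydroxyacetophenone | CC(=O)c1c(O)cc(O)cc1O | starting material
2 | pivaloyl chloride | CC(C)(C)C(Cl)=O | starting material
3 | 4-acetyl-3,5-dihydroxyphenyl pivalate | CC(=O)c1c(O)cc(OC(=O)C(C)(C)C)cc1O | intermediate
4 | isoprene | C=CC(C)=C | starting material
5 | 8-acetyl-7-hydroxy-2,2-dimethylchroman-5-yl pivalate | CC(=O)c1c(O)cc(OC(=O)C(C)(C)C)c2c1OC(C)(C)CC2 | intermediate
6 | prenyl bromide (1-bromo-3-methylbut-2-ene) | CC(C)=CCBr | starting material
7 | 1-(5,7-dihydroxy-2,2-dimethylchroman-8-yl)ethanone | CC(=O)c1c(O)cc(O)c2c1OC(C)(C)CC2 | intermediate (not isolated)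
8 | 1-[5,7-dihydroxy-2,2-dimethyl-6-(3-methylbut-2-enyl)chroman-8-yl]ethanone | CC(=O)c1c(O)c(CC=C(C)C)c(O)c2c1OC(C)(C)CC2 | intermediate
9 | dimethylthiocarbamoyl chloride | CN(C)C(Cl)=S | starting material
10 | iodomethane | CI | starting material
11 | 3-[5,7-dihydroxy-2,2-dimethyl-6-(3-methylbut-2-enyl)chroman-8-yl]-N,N-dimethyl-3-oxopropanethioamide | CN(C)C(=S)CC(=O)c1c(O)c(CC=C(C)C)c(O)c2c1OC(C)(C)CC2 | intermediate (not isolated)
12 | 1-[5,7-dihydroxy-2,2-dimethyl-6-(3-methylbut-2-enyl)chroman-8-yl]-3-(dimethylamino)-3-(methylsulfanyl)prop-2-en-1-one (geometry undefined) | CSC(=CC(=O)c1c(O)c(CC=C(C)C)c(O)c2c1OC(C)(C)CC2)N(C)C | intermediate (not isolated)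
13 | 2-(dimethylamino)-7-hydroxy-8-(3-methylbut-2-enyl)chromen-4-one with a 2,2-dimethyldihydropyran fused at C5–C6 (O on C5) | CN(C)c1cc(=O)c2c3OC(C)(C)CCc3c(O)c(CC=C(C)C)c2o1 | intermediate
14 | 2,5-dimethoxyphenol | COc1ccc(OC)c(O)c1 | starting material
15 | 3-methylbut-2-enal (prenal) | CC(C)=CC=O | starting material
16 | 5,8-dimethoxy-2,2-dimethyl-2H-chromene | COc1ccc(OC)c2OC(C)(C)C=Cc12 | intermediate
17 | 2,2-dimethyl-2H-chromene-5,8-dione | CC1(C)C=CC2=C(O1)C(=O)C=CC2=O | intermediate
18 | 13 bearing a 5,8-dihydroxy-2,2-dimethyl-2H-chromen-6-yl group at C3 | CN(C)c1oc2c(CC=C(C)C)c(O)c3CCC(C)(C)Oc3c2c(=O)c1-c1cc(O)c2OC(C)(C)C=Cc2c1O | intermediate (not isolated)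
19 | target coumaronochromone CNP0081330.0 | CC(C)=CCc1c(O)c2c(c3c(=O)c4c(oc13)oc1c3c(c(O)cc14)OC(C)(C)C=C3)OC(C)(C)CC2 | target

**Count**
Total steps: 7. Longest linear sequence: 5 (steps 1, 2, 3, 4, 7); the ring B branch is steps 5, 6, 7.

**Three steps most likely to fail, with fallbacks**

Step 7 (quinone annulation). The risks are redox exchange between hydroquinone 18 and quinone 17, and slow amine displacement. The fallback drops the carboxyl-level C2 and closes the furan oxidatively. It sets out from acetophenone 8: condensation with Me2NCH(OMe)2 (toluene, 80 °C) gives the enaminone (E)-3-(dimethylamino)-1-[5,7-dihydroxy-2,2-dimethyl-6-(3-methylbut-2-enyl)chroman-8-yl]prop-2-en-1-one F1. F1 and quinone 17 in AcOH undergo tandem arylation and chromone closure, with loss of dimethylamine, to the 2',5'-dihydroxyisoflavone 3-(5,8-dihydroxy-2,2-dimethyl-2H-chromen-6-yl)-7-hydroxy-8-prenylchromone with the C5–C6 dihydropyran F2. Ag2O (THF/Et2O, 0 °C) oxidises the hydroquinone of F2 to the chromon-3-yl chromene-5,8-dione F3. Catalytic DABCO in THF then isomerises F3 (1,6-addition at C2, enolisation to the hydroquinone, addition–elimination by the 2'-hydroxyl), and the route comes back at target 19.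

Step 4 (one-pot aminochromone synthesis). The risks are O-thiocarbamoylation of the phenoxides and incomplete ring closure. The fallback brings in C2 as carbon disulfide and the nitrogen afterwards. It sets out from 8: LiN(SiMe3)2 and CS2 in THF, then MeI (2.1 equiv), give the α-oxo ketene dithioacetal 1-[5,7-dihydroxy-2,2-dimethyl-6-(3-methylbut-2-enyl)chroman-8-yl]-3,3-bis(methylsulfanyl)prop-2-en-1-one F4. Me2NH (2 M in THF, EtOH, 60 °C) displaces one methylsulfanyl group from F4, and the route comes back at 12, which closes to 13 as in step 4.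

Step 2 (isoprene annulation on the deactivated pivalate). The risks are sluggish alkylation and double annulation. The fallback makes the C–C bond under base before the ring is closed. It sets out from 1: prenyl bromide in 10% aq KOH gives 1-[2,4,6-trihydroxy-3-(3-methylbut-2-enyl)phenyl]ethanone F5. PivCl/iPr2NEt acylates its para hydroxyl to give 4-acetyl-3,5-dihydroxy-2-(3-methylbut-2-enyl)phenyl pivalate F6. TsOH·H2O (cat.) in toluene at 60 °C closes the prenyl group of F6 onto the only neighbouring free hydroxyl, and the route comes back at 5.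

**Further compounds**
F1 | step 7 | (E)-3-(dimethylamino)-1-[5,7-dihydroxy-2,2-dimethyl-6-(3-methylbut-2-enyl)chroman-8-yl]prop-2-en-1-one | CN(C)/C=C/C(=O)c1c(O)c(CC=C(C)C)c(O)c2c1OC(C)(C)CC2
F2 | step 7 | 3-(5,8-dihydroxy-2,2-dimethyl-2H-chromen-6-yl)-7-hydroxy-8-(3-methylbut-2-enyl)chromen-4-one with the 2,2-dimethyldihydropyran fused at C5–C6 | O=c1c(-c2cc(O)c3OC(C)(C)C=Cc3c2O)coc2c(CC=C(C)C)c(O)c3CCC(C)(C)Oc3c12
F3 | step 7 | 6-(chromon-3-yl)-2,2-dimethyl-2H-chromene-5,8-dione (quinone of F2) | O=c1c(C2=CC(=O)C3=C(C=CC(C)(C)O3)C2=O)coc2c(CC=C(C)C)c(O)c3CCC(C)(C)Oc3c12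
F4 | step 4 | 1-[5,7-dihydroxy-2,2-dimethyl-6-(3-methylbut-2-enyl)chroman-8-yl]-3,3-bis(methylsulfanyl)prop-2-en-1-one | CSC(SC)=CC(=O)c1c(O)c(CC=C(C)C)c(O)c2c1OC(C)(C)CC2
F5 | step 2 | 1-[2,4,6-trihydroxy-3-(3-methylbut-2-enyl)phenyl]ethanone | CC(=O)c1c(O)cc(O)c(CC=C(C)C)c1O
F6 | step 2 | 4-acetyl-3,5-dihydroxy-2-(3-methylbut-2-enyl)phenyl pivalate | CC(=O)c1c(O)cc(OC(=O)C(C)(C)C)c(CC=C(C)C)c1O
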